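## The problem

Spiculoic acid B (27) is a trans-fused 3a,4,5,7a-tetrahydro-1H-indene. With C1 as the carboxyl carbon on C2, ring A is the cyclohexene C2–C3–C7–C8(Et)=C9–C10 and ring B the cyclopentene C3–C4(Et)=C5–C6(Me)–C7; C10 also carries an ethyl group and the styryl unit C11=C12. The five stereocentres C2, C3, C6, C7 and C10 are contiguous, and C2 and C10 are neighbouring all-carbon quaternary carbons, so the C2–C10 and C2–C3 bonds must be made by reactions that tolerate extreme crowding. Ring B offers a relay of control: C7 can be set against a removable oxygen substituent, C6 against C7, a C5 oxygen against C6, and that oxygen can pass its configuration to C3 in a suprafacial sigmatropic shift, with C2 following from the geometry of a ketene acetal. C10 is the exception: its ethyl and alkenyl substituents are nearly equal in size, so no resident centre can be relied on to set it and an external control element is needed. The four isolated alkenes, two of them trisubstituted and γ,δ to the carboxyl group, exclude strong acid (alkene migration, lactonisation) and unselective oxidants or reductants. The carboxyl carbon is shielded by C2, C3 and C10, so its protecting group has to come off without attack at the carbonyl carbon. The enabling feature is that C10 bears two alkenyl groups, C9 of ring A and C11 of the styryl unit: a C10 with two vinyl groups is prochiral, closure of C8=C9 by metathesis consumes one of them, and the other is one arylation away from the styryl group.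

## Retrosynthesis

**C12–aryl bond and ester.** Acid 27 is traced to its methyl ester 26, and 26 to the 10-vinyl ester 24 and iodobenzene (25) by cutting the C12–phenyl bond. Introducing the phenyl group last keeps the two alkenyl groups on C10 identical until ring A exists; a styryl group carried through the ring closure would compete in the metathesis. Ester 24 is smaller than 26 only by the phenyl group. The forward arylation must touch only the monosubstituted vinyl group and give the E alkene, and the ester must be cleaved at its methyl carbon.

**C8=C9 (ring A).** Cutting the ring-A double bond of 24 gives triene ester 23, with two vinyl groups on C10 and a but-1-en-2-yl group on C7. Compared with cuts at C2–C3 or C2–C10 inside the bicycle, this cut removes ring A and the C10 stereocentre together. The forward metathesis must select one of two diastereotopic vinyl groups and close onto a 1,1-disubstituted alkene.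

**C2–C3.** Ester 23 is the methyl ester of acid 22. An Ireland–Claisen transform across C2–C3 leads to allylic ester 19, and so to acid 7 and cyclopentenol 17. An intermolecular alkylation or conjugate addition would have to join a quaternary to a tertiary carbon. The [3,3] shift does this intramolecularly, moves the C5–O configuration to C3 and leaves the C4=C5 alkene where the target has it. The problem is divided into a ten-carbon and a twelve-carbon fragment. The forward step must control ketene acetal geometry and transition-state shape to set C2.

**C2–C10.** Acid 7 comes from ester 6. A Johnson–Claisen transform across C2–C10 gives dienol 3 and orthoester 4. Dienol 3 comes from dienoate 2, and 2 from ynoate 1 by addition of a vinyl copper reagent. Alkylating a propionate enolate with a tertiary electrophile is not feasible, whereas the sigmatropic route builds the quaternary carbon readily. Because both alkenyl groups on C10 are vinyl, no stereochemistry has to be controlled here.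

**C4–ethyl and C5–O.** Alcohol 17 is traced to enone 16, 16 to iodoenone 15 by cutting the C4–ethyl bond, and 15 to enone 14. Installing ethyl by α-iodination and cross-coupling is regiospecific, whereas alkylation of a saturated ketone would have to distinguish two α-positions. The forward reduction must deliver hydride to the face opposite the C6 methyl group.

**C6–methyl and C7–C8.** Enone 14 is traced to 12 (C6–CH3 cut), 12 to silyloxy ketone 11 (enone transposition by β-elimination) and 11 to silyloxy enone 8 and bromide 9 (C7–C8 cut). The silyloxy group of 8 is the single source of absolute configuration: it directs the alkenyl group anti and then leaves. A catalytic enantioselective alkenyl addition to an α-methylated cyclopentenone would be a step shorter but has little precedent. The forward steps require anti addition at C7 and methylation anti to the new substituent.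

## Roads not taken

**Alternative 1: crossed photocycloaddition with de Mayo fragmentation.**
- **Cut:** C2–C3 and C9–C10 together, through a temporary C3–C9 cyclobutane bond.
- **Forward key step:** irradiation near 350 nm makes an enol ester alkene (C3=C9) add in crossed fashion to a tethered C2=C10 enoate, giving the spiro 2-oxabicyclo[2.1.1]hexan-3-one A1.
- **Merits:** both quaternary carbons and their relative configuration arise in one intramolecular, reagent-free step. C10 is formed with ethyl and an oxygenated carbon as its distinguishing groups, so its configuration rests on the tether and not on a catalyst telling ethyl from vinyl. In this respect A1 is more secure than the chosen plan.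
- **Weak points:** no target ring is closed in A1. Fragmentation of C3–C9, unmasking of the C8 dithiane, carbonyl coupling for C8=C9, conversion of the C4 ketone into the ethyl-bearing alkene and elaboration of C11 to the styryl group add roughly ten steps. Crossed against straight regiochemistry and the facial sense relative to C6 and C7 are not assured.
- **Comparison:** the chosen plan is two steps from the target after its key step and uses no redox adjustments. It has to set the uncertainty of ketene acetal geometry at C2 and of group selection at C10 against the tether-enforced quaternary pair of A1.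

**Alternative 2: heptan-4-one annulation, then vicinal methylation and styrenylation.**
- **Cut:** C2–CH3 and C10–C11 on a preformed bicyclic ene-keto ester.
- **Forward key step:** Me2CuLi (monovalent copper) adds methyl to C2, and the resulting C10 enolate is alkenylated by (E)-styryl(phenyl)iodonium tetrafluoroborate (trivalent iodine), giving keto ester A2.
- **Merits:** a cheap symmetrical ketone supplies C8–C10 with both ethyl groups. The styryl group arrives intact with E geometry, so no late arylation is needed, and the two new groups enter a rigid bicycle trans to each other. In the directness of styryl introduction, and in deriving C10 from a ring-face preference, this road is better than the chosen plan.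
- **Weak points:** conjugate addition to a fully substituted β-carbon next to the ring fusion is among the hardest cuprate additions. The hindered tetrasubstituted enolate may undergo O-alkenylation or phenyl transfer. A2 still holds a C9 ketone and a masked C4 ketone, each of which must become a trisubstituted alkene, with regiochemical questions at C4/C5 and five to six further steps.
- **Comparison:** the chosen plan builds both quaternary carbons by intramolecular [3,3] shifts, which are less sensitive to crowding, and needs two steps after the key step. It has to set catalyst-dependent selection at C10 against the ring-controlled selectivity of A2.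

**Alternative 3: rhodium hydroacylation closing ring B last.**
- **Cut:** C4–C5 of ring B.
- **Forward key step:** [Rh(BINAP)]ClO4 (monovalent rhodium) inserts into the aldehyde C–H bond on C3, delivers hydride to C6 of an isopropenyl group on C7 and reductively eliminates, forming C4–C5 and the cyclopentanone A3.
- **Merits:** the step is catalytic and atom-economical and sets C6 under ligand control. A3 lacks only the C4 ethyl group, which an enol triflate and a cross-coupling would add, so the endgame is as short as that of the chosen plan. The stereocentre-forming event has closer precedent than a selection between two vinyl groups.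
- **Weak points:** the substrate must already contain ring A with both quaternary carbons, C3, C7 and the styryl group, so the hardest part is moved upstream unsolved. The aldehyde sits on an epimerisable methine. Acyl rhodium hydrides decarbonylate when closure is slow, which is likely for a trans-fused five-membered ring. The styryl and C8=C9 alkenes are competing acceptors.
- **Comparison:** the chosen plan addresses the quaternary pair explicitly with two Claisen rearrangements and spends its late step on C10. It has to accept that C6 rests on a kinetic methylation and not on a catalyst.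

Key step: step 14

## Route

Assumption 1: (4S)-4-[(tert-butyldimethylsilyl)oxy]cyclopent-2-en-1-one (8) is treated as a purchasable enantiopure building block.

Assumption 2: the (S)-diolate enantiomer of the molybdenum catalyst is taken as the one matched to the substrate. The sense of group selection cannot be derived by analogy, and the (R)-diolate complex would be used if the sense proves opposite.

Step 1
Reactants: 1 ethyl pent-2-ynoate
Product: 2 ethyl (2E)-3-ethylpenta-2,4-dienoate
Conditions: CH2=CHMgBr (2.2 equiv), CuBr·SMe2 (1.1 equiv), THF, −78 °C; then 1; 1 M HCl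
Reagents that add atoms: vinylmagnesium bromide, C=C[Mg]Br
Why: Conjugate addition of a vinylcuprate to an alkynoate (carbocupration) is syn-selective at low temperature and places vinyl and ethyl on the future C10; the 2E geometry is expected but has no consequence, because this carbon becomes prochiral.

Step 2
Reactants: 2 ethyl (2E)-3-ethylpenta-2,4-dienoate
Product: 3 (2E)-3-ethylpenta-2,4-dien-1-ol
Conditions: iBu2AlH (2.2 equiv), CH2Cl2, −78 → 0 °C; aq. potassium sodium tartrate
Reagents that add atoms: none
Why: 1,2-Reduction of the conjugated ester by the aluminium hydride gives the allylic alcohol and leaves the diene untouched.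

Step 3
Reactants: 3 (2E)-3-ethylpenta-2,4-dien-1-ol; 4 triethyl orthopropionate
Product: 6 ethyl 3-ethenyl-3-ethyl-2-methylpent-4-enoate (racemic), via mixed ketene acetal 5 (not isolated)
Conditions: 4 (5 equiv), EtCO2H (cat.), 140 °C, EtOH distilled off
Reagents that add atoms: none
Why: Johnson–Claisen rearrangement: alkoxy exchange, loss of ethanol and [3,3] shift of the ketene acetal form C2–C10 and the quaternary C10. C10 carries two vinyl groups and is not stereogenic, and the racemic C2 centre is erased later by enolisation.

Step 4
Reactants: 6 ethyl 3-ethenyl-3-ethyl-2-methylpent-4-enoate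
Product: 7 3-ethenyl-3-ethyl-2-methylpent-4-enoic acid (racemic)
Conditions: KOH, EtOH–H2O (3:1), reflux; then 1 M HCl
Reagents that add atoms: potassium hydroxide, [K+].[OH-]
Why: Saponification of the hindered ethyl ester by hydroxide at reflux; no stereochemical issue arises.

Step 5
Reactants: 8 (4S)-4-[(tert-butyldimethylsilyl)oxy]cyclopent-2-en-1-one; 9 2-bromobut-1-ene
Product: 11 (3R,4S)-3-(but-1-en-2-yl)-4-[(tert-butyldimethylsilyl)oxy]cyclopentan-1-one, via but-1-en-2-ylmagnesium bromide 10 (not isolated)
Conditions: 9, Mg, THF, rt; then CuBr·SMe2 (20 mol %), −78 °C; then 8; aq. NH4Cl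
Reagents that add atoms: none
Why: Copper-catalysed conjugate addition of an alkenyl Grignard reagent to a cyclopentenone; the nucleophile enters anti to the adjacent silyloxy group, which fixes C7.

Step 6
Reactants: 11 (3R,4S)-3-(but-1-en-2-yl)-4-[(tert-butyldimethylsilyl)oxy]cyclopentan-1-one
Product: 12 (4S)-4-(but-1-en-2-yl)cyclopent-2-en-1-one
Conditions: DBU, CH2Cl2, 0 °C
Reagents that add atoms: none
Why: E1cB β-elimination of the silyloxy group through the distal enolate moves the enone to the other side of the carbonyl; the C7 stereocentre is not involved.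

Step 7
Reactants: 12 (4S)-4-(but-1-en-2-yl)cyclopent-2-en-1-one
Product: 14 (4R,5S)-4-(but-1-en-2-yl)-5-methylcyclopent-2-en-1-one, via lithium dienolate 13 (not isolated)
Conditions: LiN(iPr)2, THF, −78 °C; MeI, −78 → −40 °C
Reagents that add atoms: iodomethane, CI
Why: Kinetic α'-deprotonation gives the cross-conjugated dienolate, which is methylated anti to the neighbouring but-1-en-2-yl group (enolate alkylation). C6 is thus set trans to C7, the arrangement that is also thermodynamically preferred.

Step 8
Reactants: 14 (4R,5S)-4-(but-1-en-2-yl)-5-methylcyclopent-2-en-1-one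
Product: 15 (4S,5S)-4-(but-1-en-2-yl)-2-iodo-5-methylcyclopent-2-en-1-one
Conditions: I2, pyridine, CH2Cl2, 0 °C → rt
Reagents that add atoms: iodine, II
Why: α-Iodination of the enone by conjugate addition of pyridine, iodination of the enolate and elimination; the weak base leaves the C7 hydrogen alone.

Step 9
Reactants: 15 (4S,5S)-4-(but-1-en-2-yl)-2-iodo-5-methylcyclopent-2-en-1-one
Product: 16 (4R,5S)-4-(but-1-en-2-yl)-2-ethyl-5-methylcyclopent-2-en-1-one
Conditions: Et2Zn, PdCl2(dppf) (5 mol %), THF, rt → 50 °C
Reagents that add atoms: diethylzinc, CC[Zn]CC
Why: Negishi coupling: oxidative addition of zerovalent palladium into the vinylic C–I bond, transmetalation from zinc and reductive elimination install the C4 ethyl group, the chelating diphosphine suppressing β-hydride elimination.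

Step 10
Reactants: 16 (4R,5S)-4-(but-1-en-2-yl)-2-ethyl-5-methylcyclopent-2-en-1-one
Product: 17 (1S,4R,5S)-4-(but-1-en-2-yl)-2-ethyl-5-methylcyclopent-2-en-1-ol
Conditions: (R)-2-methyl-CBS-oxazaborolidine (20 mol %), catecholborane, toluene, −78 °C
Reagents that add atoms: none
Why: CBS reduction: the oxazaborolidine binds the carbonyl with the α-substituted alkenyl side as the large group and delivers hydride to the face opposite the C6 methyl group, matched with the substrate bias, so the hydroxyl ends cis to methyl (1S). Catecholborane does not hydroborate the 1,1-disubstituted alkene at this temperature.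

Step 11
Reactants: 7 3-ethenyl-3-ethyl-2-methylpent-4-enoic acid; 17 (1S,4R,5S)-4-(but-1-en-2-yl)-2-ethyl-5-methylcyclopent-2-en-1-ol
Product: 19 (1S,4R,5S)-4-(but-1-en-2-yl)-2-ethyl-5-methylcyclopent-2-en-1-yl 3-ethenyl-3-ethyl-2-methylpent-4-enoate (both C2 epimers), via acid chloride 18 (not isolated)
Conditions: (COCl)2, DMF (cat.), CH2Cl2, 0 °C → rt; then 17, pyridine, DMAP, CH2Cl2, rt
Reagents that add atoms: none
Why: Acylation of the hindered secondary allylic alcohol by the acid chloride under nucleophilic catalysis; the two C2 epimers converge in the next step.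

Step 12
Reactants: 19 (1S,4R,5S)-4-(but-1-en-2-yl)-2-ethyl-5-methylcyclopent-2-en-1-yl 3-ethenyl-3-ethyl-2-methylpent-4-enoate
Product: 22 (2R)-2-[(1R,4R,5S)-5-(but-1-en-2-yl)-2-ethyl-4-methylcyclopent-2-en-1-yl]-3-ethenyl-3-ethyl-2-methylpent-4-enoic acid, via Z silyl ketene acetal 20 (not isolated), via trimethylsilyl ester 21 (not isolated)
Conditions: LiN(iPr)2, Me3SiCl–Et3N, THF–HMPA (4:1), −78 °C; then → 65 °C; aq. citric acid
Reagents that add atoms: none
Why: Ireland–Claisen rearrangement: deprotonation in THF–HMPA is expected to place the bulky C10 substituent cis to the oxygen anion (Z silyl ketene acetal). The [3,3] shift, through the boat transition state usual for cycloalkenyl esters, forms C2–C3 on the ring face that carried the oxygen, so C3 follows from C5 by chirality transfer and C2 from the ketene acetal geometry. C5 becomes part of the C4=C5 alkene.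

Step 13
Reactants: 22 (2R)-2-[(1R,4R,5S)-5-(but-1-en-2-yl)-2-ethyl-4-methylcyclopent-2-en-1-yl]-3-ethenyl-3-ethyl-2-methylpent-4-enoic acid
Product: 23 methyl (2R)-2-[(1R,4R,5S)-5-(but-1-en-2-yl)-2-ethyl-4-methylcyclopent-2-en-1-yl]-3-ethenyl-3-ethyl-2-methylpent-4-enoate
Conditions: MeI, K2CO3, DMF, rt
Reagents that add atoms: iodomethane, CI
Why: O-Alkylation of the carboxylate (SN2 at iodomethane) forms the ester without any attack at the shielded carbonyl carbon.

Step 14
Reactants: 23 methyl (2R)-2-[(1R,4R,5S)-5-(but-1-en-2-yl)-2-ethyl-4-methylcyclopent-2-en-1-yl]-3-ethenyl-3-ethyl-2-methylpent-4-enoate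
Product: 24 methyl (1R,3aR,4R,5S,7aS)-5-ethenyl-3,5,7-triethyl-1,4-dimethyl-3a,4,5,7a-tetrahydro-1H-indene-4-carboxylate
Conditions: Mo(=N-2,6-iPr2C6H3)(=CHCMe2Ph)[(S)-3,3'-di-tert-butyl-5,5',6,6'-tetramethylbiphenyl-2,2'-diolate] (10 mol %), C6H6, 50 °C, N2 sweep
Reagents that add atoms: none
Why: Olefin metathesis at the hexavalent molybdenum alkylidene: the initiating alkylidene exchanges with either C10 vinyl group to give a C9 alkylidene, which adds across the C8 methylene of the but-1-en-2-yl group in a [2+2] step; the molybdacyclobutane collapses to C8=C9 and Mo=CH2, which re-enters the cycle with loss of ethene. The closest known reaction type is the molybdenum-catalysed asymmetric ring-closing metathesis that desymmetrises trienes with a divinyl-substituted carbon to all-carbon quaternary centres; here the two vinyl groups are diastereotopic, not enantiotopic. Ring A closes as a six-membered carbocycle by ring-closing metathesis between a monosubstituted and a 1,1-disubstituted alkene, giving a trisubstituted cyclohexene, and the two quaternary carbons C2 and C10 in the tether favour the folded conformer. The new stereocentre C10 is controlled by the chiral diolate on molybdenum: alkylidene formation at the two vinyl groups is fast and reversible and ring formation is slow, so the product reflects the two diastereomeric metallacyclobutane transition states, in which the ligand differentiates the ethyl group from the spectator vinyl group. The resident centres C2, C3 and C7 alone distinguish these two groups only weakly, which is why catalyst control is required. The step also needs chemoselectivity against the ring-B alkene, which is trisubstituted, unstrained and flanked by C3; the two geminal vinyl groups cannot close on each other. Removal of ethene in the nitrogen stream drives the closure, and the ester is tolerated by this class of catalyst.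

Step 15
Reactants: 24 methyl (1R,3aR,4R,5S,7aS)-5-ethenyl-3,5,7-triethyl-1,4-dimethyl-3a,4,5,7a-tetrahydro-1H-indene-4-carboxylate; 25 iodobenzene
Product: 26 methyl (1R,3aR,4R,5S,7aS)-3,5,7-triethyl-1,4-dimethyl-5-[(E)-2-phenylethenyl]-3a,4,5,7a-tetrahydro-1H-indene-4-carboxylate
Conditions: Pd(OAc)2 (10 mol %), n-Bu4NCl, NaHCO3, DMF, 80 °C
Reagents that add atoms: none
Why: Heck reaction: oxidative addition of iodobenzene to zerovalent palladium formed from Pd(OAc)2, then insertion of the only monosubstituted alkene with phenyl at the terminus. β-Hydride elimination is possible only toward the benzylic carbon because C10 is quaternary, which gives the E-styrene; the trisubstituted ring alkenes do not insert.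

Step 16
Reactants: 26 methyl (1R,3aR,4R,5S,7aS)-3,5,7-triethyl-1,4-dimethyl-5-[(E)-2-phenylethenyl]-3a,4,5,7a-tetrahydro-1H-indene-4-carboxylate
Product: 27 spiculoic acid B, (1R,3aR,4R,5S,7aS)-3,5,7-triethyl-1,4-dimethyl-5-[(E)-2-phenylethenyl]-3a,4,5,7a-tetrahydro-1H-indene-4-carboxylic acid
Conditions: LiI, pyridine, reflux; then 1 M HCl, 0 °C
Reagents that add atoms: none
Why: Nucleophilic demethylation: iodide attacks the ester methyl group (SN2), so the shielded carbonyl carbon is not involved and no stereocentre or alkene is touched.

## Compound list

1 | ethyl pent-2-ynoate | CCC#CC(=O)OCC | starting material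
2 | ethyl (2E)-3-ethylpenta-2,4-dienoate | CCOC(=O)/C=C(/C=C)CC | intermediate
3 | (2E)-3-ethylpenta-2,4-dien-1-ol | OC/C=C(/C=C)CC | intermediate
4 | triethyl orthopropionate | CCC(OCC)(OCC)OCC | starting material
5 | 1-ethoxy-1-{[(2E)-3-ethylpenta-2,4-dien-1-yl]oxy}prop-1-ene (mixed ketene acetal) | CC=C(OCC)OC/C=C(/C=C)CC | intermediate (not isolated)
6 | ethyl 3-ethenyl-3-ethyl-2-methylpent-4-enoate (racemic) | CCOC(=O)C(C)C(CC)(C=C)C=C | intermediate
7 | 3-ethenyl-3-ethyl-2-methylpent-4-enoic acid (racemic) | OC(=O)C(C)C(CC)(C=C)C=C | intermediate
8 | (4S)-4-[(tert-butyldimethylsilyl)oxy]cyclopent-2-en-1-one | O=C1C=C[C@@H](O[Si](C)(C)C(C)(C)C)C1 | starting material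
9 | 2-bromobut-1-ene | C=C(Br)CC | starting material
10 | but-1-en-2-ylmagnesium bromide | C=C(CC)[Mg]Br | intermediate (not isolated)
11 | (3R,4S)-3-(but-1-en-2-yl)-4-[(tert-butyldimethylsilyl)oxy]cyclopentan-1-one | C=C(CC)[C@H]1CC(=O)C[C@@H]1O[Si](C)(C)C(C)(C)C | intermediate
12 | (4S)-4-(but-1-en-2-yl)cyclopent-2-en-1-one | C=C(CC)[C@H]1CC(=O)C=C1 | intermediate
13 | lithium (3R)-3-(but-1-en-2-yl)cyclopenta-1,4-dien-1-olate | [Li]OC1=C[C@H](C(=C)CC)C=C1 | intermediate (not isolated)
14 | (4R,5S)-4-(but-1-en-2-yl)-5-methylcyclopent-2-en-1-one | C=C(CC)[C@H]1[C@H](C)C(=O)C=C1 | intermediate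
15 | (4S,5S)-4-(but-1-en-2-yl)-2-iodo-5-methylcyclopent-2-en-1-one | C=C(CC)[C@H]1[C@H](C)C(=O)C(I)=C1 | intermediate
16 | (4R,5S)-4-(but-1-en-2-yl)-2-ethyl-5-methylcyclopent-2-en-1-one | C=C(CC)[C@H]1[C@H](C)C(=O)C(CC)=C1 | intermediate
17 | (1S,4R,5S)-4-(but-1-en-2-yl)-2-ethyl-5-methylcyclopent-2-en-1-ol | C=C(CC)[C@H]1[C@H](C)[C@H](O)C(CC)=C1 | intermediate
18 | 3-ethenyl-3-ethyl-2-methylpent-4-enoyl chloride | ClC(=O)C(C)C(CC)(C=C)C=C | intermediate (not isolated)
19 | (1S,4R,5S)-4-(but-1-en-2-yl)-2-ethyl-5-methylcyclopent-2-en-1-yl 3-ethenyl-3-ethyl-2-methylpent-4-enoate (both C2 epimers) | C=C(CC)[C@H]1[C@H](C)[C@H](OC(=O)C(C)C(CC)(C=C)C=C)C(CC)=C1 | intermediate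
20 | (Z)-trimethylsilyl ketene acetal of 19 (C10 substituent cis to OSiMe3) | C=C(CC)[C@H]1[C@H](C)[C@H](O/C(O[Si](C)(C)C)=C(\C)C(CC)(C=C)C=C)C(CC)=C1 | intermediate (not isolated)
21 | trimethylsilyl ester of 22 | C=C(CC)[C@H]1[C@H](C)C=C(CC)[C@@H]1[C@@](C)(C(=O)O[Si](C)(C)C)C(CC)(C=C)C=C | intermediate (not isolated)
22 | (2R)-2-[(1R,4R,5S)-5-(but-1-en-2-yl)-2-ethyl-4-methylcyclopent-2-en-1-yl]-3-ethenyl-3-ethyl-2-methylpent-4-enoic acid | C=C(CC)[C@H]1[C@H](C)C=C(CC)[C@@H]1[C@@](C)(C(=O)O)C(CC)(C=C)C=C | intermediate
23 | methyl (2R)-2-[(1R,4R,5S)-5-(but-1-en-2-yl)-2-ethyl-4-methylcyclopent-2-en-1-yl]-3-ethenyl-3-ethyl-2-methylpent-4-enoate | C=C(CC)[C@H]1[C@H](C)C=C(CC)[C@@H]1[C@@](C)(C(=O)OC)C(CC)(C=C)C=C | intermediate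
24 | methyl (1R,3aR,4R,5S,7aS)-5-ethenyl-3,5,7-triethyl-1,4-dimethyl-3a,4,5,7a-tetrahydro-1H-indene-4-carboxylate | CCC1=C[C@@](C=C)(CC)[C@](C)(C(=O)OC)[C@H]2C(CC)=C[C@@H](C)[C@H]12 | intermediate
25 | iodobenzene | Ic1ccccc1 | starting material
26 | methyl (1R,3aR,4R,5S,7aS)-3,5,7-triethyl-1,4-dimethyl-5-[(E)-2-phenylethenyl]-3a,4,5,7a-tetrahydro-1H-indene-4-carboxylate | CCC1=C[C@@](/C=C/c2ccccc2)(CC)[C@](C)(C(=O)OC)[C@H]2C(CC)=C[C@@H](C)[C@H]12 | intermediate
27 | spiculoic acid B, (1R,3aR,4R,5S,7aS)-3,5,7-triethyl-1,4-dimethyl-5-[(E)-2-phenylethenyl]-3a,4,5,7a-tetrahydro-1H-indene-4-carboxylic acid | CCC1=C[C@@](/C=C/c2ccccc2)(CC)[C@](C)(C(=O)O)[C@H]2C(CC)=C[C@@H](C)[C@H]12 | target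

## Step count and least certain steps

Total: 16 steps. Longest linear sequence: 12 steps (8 → 27, steps 5–16).

**Step 14 (key step).** The most likely failures are that the C9 alkylidene does not add to the crowded 1,1-disubstituted C8 methylene, so that cross-metathesis oligomers form instead of ring A, or that the two vinyl groups are not discriminated because ethyl and vinyl present nearly the same bulk to the diolate.

The fallback sets C10 by chirality transfer before the union and no longer relies on group selection. It sets out from 3 and comes back to the route at 26.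
- Oxidation of 3 with MnO2 should give (2E)-3-ethylpenta-2,4-dienal F1.
- Enantioselective phenyl transfer from a phenylzinc reagent (PhB(OH)2, Et2Zn) under a chiral amino alcohol should give (1R,2E)-3-ethyl-1-phenylpenta-2,4-dien-1-ol F2.
- Acylation with propanoyl chloride should give (1R,2E)-3-ethyl-1-phenylpenta-2,4-dien-1-yl propanoate F3.
- Ireland–Claisen rearrangement of F3 through a chair with phenyl pseudo-equatorial should transfer the carbinol configuration to C10 and create the E-styryl group, giving (3R,4E)-3-ethenyl-3-ethyl-2-methyl-5-phenylpent-4-enoic acid F4.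
- Esterification with 17 as in step 11 should give (1S,4R,5S)-4-(but-1-en-2-yl)-2-ethyl-5-methylcyclopent-2-en-1-yl (3R,4E)-3-ethenyl-3-ethyl-2-methyl-5-phenylpent-4-enoate F5.
- Rearrangement as in step 12 should give (2R,3R,4E)-2-[(1R,4R,5S)-5-(but-1-en-2-yl)-2-ethyl-4-methylcyclopent-2-en-1-yl]-3-ethenyl-3-ethyl-2-methyl-5-phenylpent-4-enoic acid F6.
- Methylation as in step 13 should give methyl (2R,3R,4E)-2-[(1R,4R,5S)-5-(but-1-en-2-yl)-2-ethyl-4-methylcyclopent-2-en-1-yl]-3-ethenyl-3-ethyl-2-methyl-5-phenylpent-4-enoate F7.
- Ring closure of F7 with the achiral complex Mo(=N-2,6-iPr2C6H3)(=CHCMe2Ph)[OCMe(CF3)2]2 should give 26 directly, the single vinyl group engaging the catalyst far faster than the styryl group.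

**Step 12.** Two things can go wrong. Enolisation may give the other ketene acetal geometry, or the shift may run through a chair in place of the boat; either inverts C2. Alternatively the [3,3] shift between two fully substituted carbons may be so slow that the enolate fragments to a ketene.

The fallback reverses the order of the two rearrangements, so that C2–C3 is made from a simple propanoate and the quaternary C2 is set afterwards by face selection on a ring-bearing ketene acetal. It sets out from 17 and 3 and comes back at 22.
- Propanoylation of 17 should give (1S,4R,5S)-4-(but-1-en-2-yl)-2-ethyl-5-methylcyclopent-2-en-1-yl propanoate F8.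
- Ireland–Claisen rearrangement should give 2-[(1S,4R,5S)-5-(but-1-en-2-yl)-2-ethyl-4-methylcyclopent-2-en-1-yl]propanoic acid F9, whose C2 configuration is irrelevant.
- Esterification of F9 with 3 through its acid chloride should give (2E)-3-ethylpenta-2,4-dien-1-yl 2-[(1S,4R,5S)-5-(but-1-en-2-yl)-2-ethyl-4-methylcyclopent-2-en-1-yl]propanoate F10.
- A second Ireland–Claisen rearrangement of F10, forming C2–C10 on the dienyl terminus, should give 22.

**Step 7.** Deprotonation may occur at the doubly allylic C7 hydrogen instead of the α'-position, with loss of configuration or migration of the side-chain alkene into conjugation. Proton exchange between product and enolate may lead to double methylation.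

The fallback introduces the methyl group before the enone exists. It sets out from 8 and Grignard reagent 10 and comes back at 14.
- Addition of the stoichiometric magnesium cuprate from 10 and CuBr·SMe2 to 8, with the regiodefined enolate trapped in the same flask by iodomethane in the presence of HMPA, should give (2S,3R,4S)-3-(but-1-en-2-yl)-4-[(tert-butyldimethylsilyl)oxy]-2-methylcyclopentan-1-one F11.
- Elimination of F11 with DBU as in step 6 should give 14.

**Step 15.** Insertion at a vinyl group flanked by two quaternary carbons may be slow, so that the catalyst aggregates to palladium metal before conversion, or palladium hydride may move the ring alkenes.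

The fallback replaces the arylation by olefin cross-metathesis. It sets out from 24 and comes back at 26.
- Treatment of 24 with excess styrene and RuCl2(H2IMes)(=CH-C6H4-2-OiPr), the second-generation Hoveyda–Grubbs catalyst, should give 26 with loss of ethene; the E-alkene is the expected outcome.
- The route through F1 to F7 described for step 14 also bypasses this step.

## Further compounds

F1 | step 14 | (2E)-3-ethylpenta-2,4-dienal | O=C/C=C(/C=C)CC
F2 | step 14 | (1R,2E)-3-ethyl-1-phenylpenta-2,4-dien-1-ol | O[C@@H](c1ccccc1)/C=C(/C=C)CC
F3 | step 14 | (1R,2E)-3-ethyl-1-phenylpenta-2,4-dien-1-yl propanoate | CCC(=O)O[C@@H](c1ccccc1)/C=C(/C=C)CC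
F4 | step 14 | (3R,4E)-3-ethenyl-3-ethyl-2-methyl-5-phenylpent-4-enoic acid (both C2 epimers) | C=C[C@@](/C=C/c1ccccc1)(CC)C(C)C(=O)O
F5 | step 14 | (1S,4R,5S)-4-(but-1-en-2-yl)-2-ethyl-5-methylcyclopent-2-en-1-yl (3R,4E)-3-ethenyl-3-ethyl-2-methyl-5-phenylpent-4-enoate | C=C(CC)[C@H]1[C@H](C)[C@H](OC(=O)C(C)[C@](CC)(C=C)/C=C/c2ccccc2)C(CC)=C1
F6 | step 14 | (2R,3R,4E)-2-[(1R,4R,5S)-5-(but-1-en-2-yl)-2-ethyl-4-methylcyclopent-2-en-1-yl]-3-ethenyl-3-ethyl-2-methyl-5-phenylpent-4-enoic acid | C=C(CC)[C@H]1[C@H](C)C=C(CC)[C@@H]1[C@@](C)(C(=O)O)[C@](CC)(C=C)/C=C/c1ccccc1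
F7 | step 14 | methyl (2R,3R,4E)-2-[(1R,4R,5S)-5-(but-1-en-2-yl)-2-ethyl-4-methylcyclopent-2-en-1-yl]-3-ethenyl-3-ethyl-2-methyl-5-phenylpent-4-enoate | C=C(CC)[C@H]1[C@H](C)C=C(CC)[C@@H]1[C@@](C)(C(=O)OC)[C@](CC)(C=C)/C=C/c1ccccc1
F8 | step 12 | (1S,4R,5S)-4-(but-1-en-2-yl)-2-ethyl-5-methylcyclopent-2-en-1-yl propanoate | C=C(CC)[C@H]1[C@H](C)[C@H](OC(=O)CC)C(CC)=C1
F9 | step 12 | 2-[(1S,4R,5S)-5-(but-1-en-2-yl)-2-ethyl-4-methylcyclopent-2-en-1-yl]propanoic acid | C=C(CC)[C@H]1[C@H](C)C=C(CC)[C@@H]1C(C)C(=O)O
F10 | step 12 | (2E)-3-ethylpenta-2,4-dien-1-yl 2-[(1S,4R,5S)-5-(but-1-en-2-yl)-2-ethyl-4-methylcyclopent-2-en-1-yl]propanoate | C=C(CC)[C@H]1[C@H](C)C=C(CC)[C@@H]1C(C)C(=O)OC/C=C(/C=C)CC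
F11 | step 7 | (2S,3R,4S)-3-(but-1-en-2-yl)-4-[(tert-butyldimethylsilyl)oxy]-2-methylcyclopentan-1-one | C=C(CC)[C@H]1[C@H](C)C(=O)C[C@@H]1O[Si](C)(C)C(C)(C)C
F0 | step 15 | none | none
A1 | alternative 1 | spiro 2-oxabicyclo[2.1.1]hexan-3-one photoadduct with quaternary C2 and C10, C8 as dithiane, silyloxymethyl on C10 | O=C1C[C@@H](C)[C@H](C2(CC)SCCCS2)[C@]13[C@@H]4OC(=O)[C@@]3(C)[C@@]4(CC)CO[Si](C)(C)C(C)(C)C
A2 | alternative 2 | C9-keto ester with quaternary C2 (Me, CO2Me) and C10 (Et, styryl), C4 ketone as dioxolane | CC[C@H]1C(=O)[C@@](/C=C/c2ccccc2)(CC)[C@](C)(C(=O)OC)[C@@H]2[C@@H]1[C@H](C)CC23OCCO3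
A3 | alternative 3 | trans-fused bicyclic C4 ketone lacking the C4 ethyl group | CCC1=C[C@@](/C=C/c2ccccc2)(CC)[C@](C)(C(=O)OC)[C@H]2C(=O)C[C@@H](C)[C@H]12
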